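Readings and results were computed for an exercise.

A plateau is easily taken for an equilibrium, but a catalyst that wears out (catalyst deactivation) can draw the same flat line, so before giving you your quick number we tried that second reading on the stalls you point to.

| setting | green | amber | ochre | birch | elm | oak |
|---|---|---|---|---|---|---|
| starting material | 10 mM | 40 mM | 20 mM | 20 mM | 20 mM | 20 mM |
| second substrate | 40 mM | 40 mM | 40 mM | 40.0 mM | 40.0 mM | 40.0 mM |
| partner | 21 mM | 21 mM | 42 mM | 21.0 mM | 21.0 mM | 21.0 mM |
| free catalyst | 42 µM | 42 µM | 42 µM | 42 µM | 42 µM | 42 µM |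
| temperature | 75 °C | 105 °C | 75 °C | 105 °C | 130 °C | 80 °C |
| remark | run made earlier | run made earlier | run made earlier |  |  |  |
| time |  |  |  | 5.0 min | 5.0 min | 5.0 min |

| run | time / min | target / % | starting material / % |
|---|---|---|---|
| green | 4.00 | 41.6 | 57.8 |
| green | 8.00 | 55.7 | 44.8 |
| green | 12.0 | 61.4 | 38.1 |
| green | 20.0 | 67.2 | 34.2 |
| amber | 1.00 | 25.1 | 74.9 |
| amber | 2.00 | 30.5 | 69.2 |
| amber | 3.00 | 32.4 | 68.5 |
| amber | 4.00 | 32.2 | 66.9 |
| ochre | 4.00 | 48.5 | 51.4 |
| ochre | 8.00 | 65.3 | 33.7 |
| ochre | 12.0 | 73.7 | 26.6 |
| ochre | 20.0 | 78.5 | 20.7 |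

(each reading ± 0.5 percentage points)

- a reading or a percentage of target counts all its forms, free or not

- which flask leads in amount of target, in percent of the starting material charged ("all alike" within 1.5 percentage points) (birch / elm / oak / all alike)
- how much target is there at the end, in percent of the starting material charged: birch
- how much target is there at the end, in percent of the starting material charged: elm
- how much target is there at the end, in percent of the starting material charged: oak

Suppose that each bit of target costs the catalyst a share of its life inversely proportional to the product of starting material and partner still present, as it would if target forms in proportion to both while the wearing out keeps its own pace. Adding these costs from the start to the stall gives one figure per temperature, the stall budget: ln[a(b−p)/(b(a−p))]/(b−a), with a and b the charges of starting material and partner and p the target at the stall, in mM. This neglects any partner used otherwise.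

Amber reads as stopped, standing at 32.4% and then 32.2%, so its last reading gives a budget of 0.0296 mM⁻¹ at 105 °C. Green's readings are still rising, so its last reading gives a low estimate, 0.0663 mM⁻¹ at 75 °C. We let the budget shrink by a constant factor per degree, which gives 0.0151 mM⁻¹ for elm and 0.0579 mM⁻¹ for oak.

Solving for p, our estimated stalls are 38.6% for birch, 24.2% for elm and 55.6% for oak. We expect oak to lead, though still short of its estimated stall at the asked time.

The forecast reads the stalls differently, as “a reversible step pulled forward by partner binding the target”. It gives 42.5% for birch, 31% for elm and 49% for oak, with oak leading. It agrees with us on the lead but stands higher than our estimated stalls for birch and elm.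

The flasks give 37.1% for birch, 21.0% for elm and 45.4% for oak, so oak leads.

    starting material + free catalyst ⇌ catalyst intermediate A (K = 64.9 M⁻¹, k = 232 M⁻¹ s⁻¹, Ea = 57.0 kJ mol⁻¹, ΔH = −23.0 kJ mol⁻¹)
    partner + catalyst intermediate A → free catalyst + target (k = 657 M⁻¹ s⁻¹, Ea = 36.0 kJ mol⁻¹)
    second substrate + free catalyst ⇌ catalyst intermediate B (K = 23.0 M⁻¹, k = 157 M⁻¹ s⁻¹, Ea = 58.0 kJ mol⁻¹, ΔH = −43.0 kJ mol⁻¹)
    partner + catalyst intermediate B → free catalyst + second product (k = 128 M⁻¹ s⁻¹, Ea = 36.0 kJ mol⁻¹)
    catalyst intermediate B → spent catalyst (k = 0.0101 s⁻¹, Ea = 111 kJ mol⁻¹)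
    free catalyst + target ⇌ idle complex, settled at all times (K = 33.0 M⁻¹, ΔH = −15.0 kJ mol⁻¹)
    (constants at 80 °C)

Put back into the formula, birch's result gives a budget of 0.0277 mM⁻¹, against amber's 0.0296 mM⁻¹. Oak, left until 50.0 min, reaches 57.6%, against our estimated stall of 55.6%. Elm shows the stall: it ends at 21.0% through free catalyst binding second substrate together with the loss of catalyst intermediate B to spent catalyst. With that loss taken away, elm gives 87.3%. In elm, spent catalyst already stands at >99.9% of the catalyst charged after 2.50 min.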